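**Plan**
1. The target is 5,2',5'-trihydroxy-7,3',4'-trimethoxyflavone. In retrosynthesis, C3–H and the 2'-OH are first reconnected through one carbonyl carbon, giving a temporary lactone ring D (C3–C(=O)–O2'). The cuts that follow are C2–C1', then the ester bond C(=O)–O2', then ring C back to an acetophenone.
2. Enabling feature: O2' sits on the ring B carbon next to C1', and C3 is the neighbour of C2 in pyranone ring C. A C3–C(=O)–O2' ester therefore makes C1' and C2 the two ends of a six-atom chain, and C1'–Br and C2–H are the only pair that can meet.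
3. Forward: rings A and B are purchased. Ring C comes from a Vilsmeier–Haack reaction on the monobenzylated acetophenone, and the 3-formyl group is oxidised to the acid.
4. Ring B is prepared from 2,3-dimethoxyphenol by para-oxidation, reduction, monobenzylation and bromination ortho to the free OH. Esterification then joins the two halves.
5. Palladium forms C2–C1' and closes ring D. Hydrogenolysis followed by hot aqueous acid removes the bridge carbon as CO2 and restores C3–H and the 2'-OH.
6. The target has no stereocentre, so only site selectivity needs control. The tether, the bromine and the symmetry of two intermediates provide it.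

Key step: step 9

Remark on the chemistry: flavone numbering is used throughout (ring A benzo, ring C pyranone, ring B 2-aryl, ring D the temporary lactone), and compounds 1, 2 and 6 are taken as catalogue chemicals.
Remark on the chemistry: the acid released from ring D holds the 2'-OH cis to it across C2=C3 and would relactonise on isolation, and hydroxide is expected to attack the doubly activated C2. The bridge is therefore excised in hot aqueous acid, where ring opening is reversible and only loss of CO2 is not.

Step 1
Reactants: 1 2',6'-dihydroxy-4'-methoxyacetophenone; 2 benzyl bromide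
Product: 3 1-[2-(benzyloxy)-6-hydroxy-4-methoxyphenyl]ethanone
Conditions: BnBr (1.05 equiv), K2CO3 (1.1 equiv), acetone, reflux
Reagents that add atoms: benzyl bromide (2), BrCc1ccccc1
Why: Williamson etherification of two equivalent OH groups, in which the remaining OH is hydrogen-bonded to the acetyl carbonyl after the first alkylation, so one equivalent of benzyl bromide should stop at the monoether.

Step 2
Reactants: 3 1-[2-(benzyloxy)-6-hydroxy-4-methoxyphenyl]ethanone
Product: 4 5-(benzyloxy)-7-methoxy-4-oxo-4H-chromene-3-carbaldehyde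
Conditions: POCl3 (4 equiv), DMF, 0 °C to 50 °C; then ice-water
Reagents that add atoms: N,N-dimethylformamide, CN(C)C=O; water, O
Why: Vilsmeier–Haack double formylation of the acetyl CH3 of an o-hydroxyacetophenone, with closure of the phenol oxygen onto one iminium carbon, is the standard route to 3-formylchromones and builds ring C, while the acyl group deactivates ring A towards nuclear formylation.

Step 3
Reactants: 4 5-(benzyloxy)-7-methoxy-4-oxo-4H-chromene-3-carbaldehyde
Product: 5 5-(benzyloxy)-7-methoxy-4-oxo-4H-chromene-3-carboxylic acid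
Conditions: NaClO2, NaH2PO4, 2-methyl-2-butene, t-BuOH–THF–H2O, 0 °C to rt
Reagents that add atoms: sodium chlorite, [Na+].[O-]Cl=O
Why: Pinnick oxidation works near pH 4, which leaves the electrophilic C2 and the benzyl ether untouched, and the alkene removes HOCl before it can chlorinate ring A.

Step 4
Reactants: 6 2,3-dimethoxyphenol
Product: 7 2,3-dimethoxy-1,4-benzoquinone
Conditions: (KSO3)2NO (2.5 equiv), KH2PO4 buffer, H2O–acetone, rt
Reagents that add atoms: potassium nitrosodisulfonate, [K+].[K+].[O]N(S(=O)(=O)[O-])S(=O)(=O)[O-]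
Why: Teuber oxidation, in which one nitrosodisulfonate radical abstracts the phenolic hydrogen and a second delivers oxygen to the free para position, converts such phenols into p-quinones.

Step 5
Reactants: 7 2,3-dimethoxy-1,4-benzoquinone
Product: 8 2,3-dimethoxybenzene-1,4-diol
Conditions: Na2S2O4, H2O–EtOAc, rt, Ar
Reagents that add atoms: none
Why: Dithionite reduction of a quinone to its hydroquinone is fast, and the two-phase medium carries the air-sensitive diol into the organic layer.

Step 6
Reactants: 8 2,3-dimethoxybenzene-1,4-diol; 2 benzyl bromide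
Product: 9 4-(benzyloxy)-2,3-dimethoxyphenol
Conditions: BnBr (1.0 equiv), K2CO3 (1.0 equiv), DMF, rt, Ar
Reagents that add atoms: benzyl bromide (2), BrCc1ccccc1
Why: Williamson etherification of a symmetric diol raises no question of site but only of degree, and the monoether should separate from the neutral diether by extraction into aqueous base and from the diol by the water solubility of the latter.

Step 7
Reactants: 9 4-(benzyloxy)-2,3-dimethoxyphenol
Product: 10 4-(benzyloxy)-6-bromo-2,3-dimethoxyphenol
Conditions: NBS (1.0 equiv), CH2Cl2, −20 to 0 °C, dark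
Reagents that add atoms: N-bromosuccinimide, O=C1CCC(=O)N1Br
Why: In this electrophilic aromatic bromination the free OH outranks the benzyl ether as a director, its para position is blocked, and each methoxy group is para to one open site so the two cancel, which should send bromine to C6 as it does in 4-alkoxyphenols.

Step 8
Reactants: 5 5-(benzyloxy)-7-methoxy-4-oxo-4H-chromene-3-carboxylic acid; 10 4-(benzyloxy)-6-bromo-2,3-dimethoxyphenol
Product: 12 4-(benzyloxy)-6-bromo-2,3-dimethoxyphenyl 5-(benzyloxy)-7-methoxy-4-oxo-4H-chromene-3-carboxylate, via chromone-3-carbonyl chloride 11 (not isolated)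
Conditions: (COCl)2, cat. DMF, CH2Cl2, 0 °C to rt, evaporate; then 10, Et3N, cat. DMAP, CH2Cl2, 0 °C to rt
Reagents that add atoms: oxalyl chloride, O=C(Cl)C(=O)Cl (supplies the chlorine of 11 only)
Why: Acid chloride formation followed by DMAP-catalysed O-acylation is forceful enough for a phenol flanked by Br and OMe, and tertiary amines cannot open the pyranone permanently at C2.

Step 9
Reactants: 12 4-(benzyloxy)-6-bromo-2,3-dimethoxyphenyl 5-(benzyloxy)-7-methoxy-4-oxo-4H-chromene-3-carboxylate
Product: 13 2,8-bis(benzyloxy)-3,4,10-trimethoxy-6H,7H-chromeno[4,3-b]chromene-6,7-dione (the flavone with C3 and O2' bridged by a lactone carbonyl)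
Conditions: Pd(OAc)2 (10 mol %), PCy3·HBF4 (20 mol %), dry K2CO3 (2 equiv), PivOH (30 mol %), DMA, 110 °C, Ar
Reagents that add atoms: none
Why: Proposed new method: Pd(OAc)2 is reduced in situ to a zerovalent palladium–PCy3 complex that inserts into C1'–Br, bromide is exchanged for pivalate, and carboxylate-assisted concerted metalation–deprotonation of C2–H (acidified by O1 and by the carbonyl groups on C3 and C4) gives a seven-membered diorganopalladium ring whose reductive elimination forms C2–C1'. The closest known reaction types are the palladium-catalysed intramolecular direct arylation of 2-halophenyl arenecarboxylates to 6H-benzo[c]chromen-6-ones and the intermolecular C2–H arylation of chromones; their union on a chromone-3-carboxylate, where the C–H partner is a vinylogous ester carbon and the tether an activated aryl ester, has not been shown. The single ring formed is the six-membered lactone D, closed through a C(sp2)–C(sp2) bond in a 6-endo sense because both C2 and C3 of the attacked double bond end up inside the new ring, and a Heck-type carbopalladation at C2 followed by base-induced loss of HPdBr would give the same product. No stereocentre is created. The step needs site selectivity on both rings and survival of the ester: bromine fixes C1', the tether lets only C2–H reach palladium (C6–H, C8–H and the benzyl rings are out of range, and the 5'-benzyloxy group is meta to bromine and cannot cyclise), and dry carbonate with only catalytic pivalate keeps oxygen nucleophiles away from the ester carbonyl and from C2.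

Step 10
Reactants: 13 2,8-bis(benzyloxy)-3,4,10-trimethoxy-6H,7H-chromeno[4,3-b]chromene-6,7-dione
Product: 14 2,8-dihydroxy-3,4,10-trimethoxy-6H,7H-chromeno[4,3-b]chromene-6,7-dione
Conditions: H2 (1 atm), 10% Pd/C, THF–EtOAc, rt
Reagents that add atoms: none
Why: Catalytic hydrogenolysis of aryl benzyl ethers is neutral and leaves the tetrasubstituted C2=C3 bond, the lactone and the methyl ethers alone, and it frees the 5-OH whose hydrogen bond to C4=O biases the next step.

Step 11
Reactants: 14 2,8-dihydroxy-3,4,10-trimethoxy-6H,7H-chromeno[4,3-b]chromene-6,7-dione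
Product: 16 5,2',5'-trihydroxy-7,3',4'-trimethoxyflavone, via ring-opened flavone-3-carboxylic acid 15 (not isolated)
Conditions: 6 M aq HCl–AcOH (1:2), reflux, Ar
Reagents that add atoms: water, O (its oxygen enters 15 and leaves again in CO2)
Why: This is an acid-catalysed hydrolysis–decarboxylation of a 3-acyl-4-oxy-2-pyranone (the reaction type that turns dehydroacetic acid into 2,6-dimethyl-4-pyranone), in which opening of ring D is reversible but acid 15 or its C2 hydrate loses CO2 irreversibly, and if ring C opens on the way the resulting 1,3-diketone should reclose through the ring A phenol onto the unhindered ring B carbonyl, because only that mode regains the 5-OH to C4=O hydrogen bond and a coplanar 2-aryl group.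

**Compound list**
1 | 2',6'-dihydroxy-4'-methoxyacetophenone | CC(=O)c1c(O)cc(OC)cc1O | starting material
2 | benzyl bromide | BrCc1ccccc1 | starting material
3 | 1-[2-(benzyloxy)-6-hydroxy-4-methoxyphenyl]ethanone | CC(=O)c1c(O)cc(OC)cc1OCc1ccccc1 | intermediate
4 | 5-(benzyloxy)-7-methoxy-4-oxo-4H-chromene-3-carbaldehyde | COc1cc(OCc2ccccc2)c2c(=O)c(C=O)coc2c1 | intermediate
5 | 5-(benzyloxy)-7-methoxy-4-oxo-4H-chromene-3-carboxylic acid | COc1cc(OCc2ccccc2)c2c(=O)c(C(=O)O)coc2c1 | intermediate
6 | 2,3-dimethoxyphenol | COc1cccc(O)c1OC | starting material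
7 | 2,3-dimethoxy-1,4-benzoquinone | COC1=C(OC)C(=O)C=CC1=O | intermediate
8 | 2,3-dimethoxybenzene-1,4-diol | COc1c(O)ccc(O)c1OC | intermediate
9 | 4-(benzyloxy)-2,3-dimethoxyphenol | COc1c(O)ccc(OCc2ccccc2)c1OC | intermediate
10 | 4-(benzyloxy)-6-bromo-2,3-dimethoxyphenol | COc1c(O)c(Br)cc(OCc2ccccc2)c1OC | intermediate
11 | 5-(benzyloxy)-7-methoxy-4-oxo-4H-chromene-3-carbonyl chloride (not isolated) | COc1cc(OCc2ccccc2)c2c(=O)c(C(=O)Cl)coc2c1 | intermediate
12 | 4-(benzyloxy)-6-bromo-2,3-dimethoxyphenyl 5-(benzyloxy)-7-methoxy-4-oxo-4H-chromene-3-carboxylate | COc1cc(OCc2ccccc2)c2c(=O)c(C(=O)Oc3c(Br)cc(OCc4ccccc4)c(OC)c3OC)coc2c1 | intermediate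
13 | 2,8-bis(benzyloxy)-3,4,10-trimethoxy-6H,7H-chromeno[4,3-b]chromene-6,7-dione | COc1cc(OCc2ccccc2)c2c(=O)c3c(oc2c1)-c1cc(OCc2ccccc2)c(OC)c(OC)c1OC3=O | intermediate
14 | 2,8-dihydroxy-3,4,10-trimethoxy-6H,7H-chromeno[4,3-b]chromene-6,7-dione | COc1cc(O)c2c(=O)c3c(oc2c1)-c1cc(O)c(OC)c(OC)c1OC3=O | intermediate
15 | 2-(2,5-dihydroxy-3,4-dimethoxyphenyl)-5-hydroxy-7-methoxy-4-oxo-4H-chromene-3-carboxylic acid (not isolated) | COc1cc(O)c2c(=O)c(C(=O)O)c(-c3cc(O)c(OC)c(OC)c3O)oc2c1 | intermediate
16 | 5,2',5'-trihydroxy-7,3',4'-trimethoxyflavone (CNP0170944.0) | COc1cc(O)c2c(=O)cc(-c3cc(O)c(OC)c(OC)c3O)oc2c1 | target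

**Total step count:** 11
**Longest linear sequence:** 8 steps (6 to 16 through steps 4, 5, 6, 7, 8, 9, 10, 11)

**Steps most likely to fail**

Step 9. The activated aryl ester may be cleaved by carbonate or pivalate before oxidative addition, the arylpalladium species may be reduced to Ar–H, or the pyranone may be opened at C2.
- The fallback gives up C2–C1' as the coupling site and closes ring C last by a Baker–Venkataraman sequence. It sets out from 10 and 3.
- Benzylation of 10 (2, K2CO3, DMF) gives 1,4-bis(benzyloxy)-5-bromo-2,3-dimethoxybenzene F1.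
- Bromine–lithium exchange (n-BuLi, THF, −78 °C) and quenching with CO2 give 2,5-bis(benzyloxy)-3,4-dimethoxybenzoic acid F2.
- Esterification with 3 (EDC, DMAP, CH2Cl2) gives 2-acetyl-3-(benzyloxy)-5-methoxyphenyl 2,5-bis(benzyloxy)-3,4-dimethoxybenzoate F3.
- KOH in pyridine at 50 °C moves the aroyl group onto the acetyl carbon and gives 1-[2-(benzyloxy)-6-hydroxy-4-methoxyphenyl]-3-[2,5-bis(benzyloxy)-3,4-dimethoxyphenyl]propane-1,3-dione F4.
- AcOH with catalytic H2SO4 cyclodehydrates F4 to 5-(benzyloxy)-2-[2,5-bis(benzyloxy)-3,4-dimethoxyphenyl]-7-methoxy-4H-chromen-4-one F5.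
- Hydrogenolysis (H2, Pd/C) comes back to the route at 16.

Step 11. The coumarin-type lactone may resist opening. Alternatively, ring C may open and the ring A acyl group may then be lost by retro-Claisen cleavage, or the ring may reclose through the ring B phenol.
- The fallback opens the bridge by oxidation instead of hydrolysis, using the para relation between O2' and the 5'-OH. It sets out from 14.
- PhI(OAc)2 in MeCN–H2O at 0 °C oxidises ring B to the quinone and expels the carboxylate from C2', the reaction type that converts 6-hydroxydihydrocoumarins into quinone acids. The product is 2-(4,5-dimethoxy-3,6-dioxocyclohexa-1,4-dien-1-yl)-5-hydroxy-7-methoxy-4-oxo-4H-chromene-3-carboxylic acid F6.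
- F6 carries no phenol on ring B, so it can neither relactonise nor reclose the wrong way.
- Protodecarboxylation with catalytic Ag2CO3 and AcOH in DMSO at 120 °C gives 2-(4,5-dimethoxy-3,6-dioxocyclohexa-1,4-dien-1-yl)-5-hydroxy-7-methoxy-4H-chromen-4-one F7.
- Na2S2O4 in H2O–EtOAc reduces the quinone and comes back to the route at 16.

Step 7. The very electron-rich hydroquinone monoether may be oxidised to the quinone with loss of benzyl, or bromine may enter next to the benzyloxy group.
- The fallback places bromine by directed ortho-metalation instead of electrophilic substitution. It sets out from 9.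
- ClC(O)NEt2 with NaH in THF gives 4-(benzyloxy)-2,3-dimethoxyphenyl diethylcarbamate F8.
- s-BuLi–TMEDA in THF at −78 °C lithiates the only open position next to the carbamate. Quenching with BrCF2CF2Br gives 4-(benzyloxy)-6-bromo-2,3-dimethoxyphenyl diethylcarbamate F9.
- KOH in refluxing EtOH removes the carbamate and comes back to the route at 10.

**Further compounds**
F1 | step 9 | 1,4-bis(benzyloxy)-5-bromo-2,3-dimethoxybenzene | COc1c(OCc2ccccc2)c(Br)cc(OCc2ccccc2)c1OC
F2 | step 9 | 2,5-bis(benzyloxy)-3,4-dimethoxybenzoic acid | COc1c(OCc2ccccc2)cc(C(=O)O)c(OCc2ccccc2)c1OC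
F3 | step 9 | 2-acetyl-3-(benzyloxy)-5-methoxyphenyl 2,5-bis(benzyloxy)-3,4-dimethoxybenzoate | CC(=O)c1c(OCc2ccccc2)cc(OC)cc1OC(=O)c1cc(OCc2ccccc2)c(OC)c(OC)c1OCc1ccccc1
F4 | step 9 | 1-[2-(benzyloxy)-6-hydroxy-4-methoxyphenyl]-3-[2,5-bis(benzyloxy)-3,4-dimethoxyphenyl]propane-1,3-dione | COc1cc(O)c(C(=O)CC(=O)c2cc(OCc3ccccc3)c(OC)c(OC)c2OCc2ccccc2)c(OCc2ccccc2)c1
F5 | step 9 | 5-(benzyloxy)-2-[2,5-bis(benzyloxy)-3,4-dimethoxyphenyl]-7-methoxy-4H-chromen-4-one | COc1cc(OCc2ccccc2)c2c(=O)cc(-c3cc(OCc4ccccc4)c(OC)c(OC)c3OCc3ccccc3)oc2c1
F6 | step 11 | 2-(4,5-dimethoxy-3,6-dioxocyclohexa-1,4-dien-1-yl)-5-hydroxy-7-methoxy-4-oxo-4H-chromene-3-carboxylic acid | COc1cc(O)c2c(=O)c(C(=O)O)c(C3=CC(=O)C(OC)=C(OC)C3=O)oc2c1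
F7 | step 11 | 2-(4,5-dimethoxy-3,6-dioxocyclohexa-1,4-dien-1-yl)-5-hydroxy-7-methoxy-4H-chromen-4-one | COc1cc(O)c2c(=O)cc(C3=CC(=O)C(OC)=C(OC)C3=O)oc2c1
F8 | step 7 | 4-(benzyloxy)-2,3-dimethoxyphenyl diethylcarbamate | CCN(CC)C(=O)Oc1ccc(OCc2ccccc2)c(OC)c1OC
F9 | step 7 | 4-(benzyloxy)-6-bromo-2,3-dimethoxyphenyl diethylcarbamate | CCN(CC)C(=O)Oc1c(Br)cc(OCc2ccccc2)c(OC)c1OC
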